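**Plan**

- Retrosynthesis cuts C12=C13 first (aldol condensation with the C13–C16 lactone). It then cuts C4–C5 and C9–C10 together, opening both carbocycles to an acyclic epoxy diene allylsilane. Last come C6–C7 (sulfone alkylation), C3=C4 (olefination) and C8–C17 (carbomagnesiation).
- Forward: allylsilane bromide 8 (from 3-butyn-1-ol) and sulfone alcohol 17 (from geranyl bromide) are joined at C6–C7 and the product is epoxidised. One cascade then closes ring A and ring B. The C11–C12 arm is oxidised and condensed with the lactone, and the acetate goes on last.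
- Enabling feature: the trans-fused rings A and B (fusion C5–C10) carry the C3 carbinol, quaternary C4 (C18 methyl, axial C19 CH2OH), C5, C10 (C20 methyl) and C9 next to the exocyclic C8=C17. This is the pattern a chair–chair fold of an (E,Z) diene leaves when a C3–C4 epoxide starts the closure and an allylsilane (C17–C8=C9) ends it.
- Stereochemistry: C3 and C4 come from Sharpless epoxidation of a Z allylic alcohol, with inversion at C4 in the cascade. C5, C10 and C9 come from the alkene geometries through the chair–chair transition state. C14 comes from (S)-3-hydroxy-γ-butyrolactone, and the 12E alkene from an E1cB elimination.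

Key step: step 14

Remark: labdane numbering is used throughout (C3 carbinol; C4 with C18 methyl and C19 CH2OH; C8=C17; C11–C12 arm; lactone C13–C16 with C14 carbinol).

**Route**

Step 1
Reactants: 1 3-butyn-1-ol
Product: 2 tert-butyl(but-3-yn-1-yloxy)diphenylsilane
Conditions: TBDPSCl, imidazole, CH2Cl2, 0 °C to rt
Reagents that add atoms: tert-butyl(chloro)diphenylsilane, CC(C)(C)[Si](Cl)(c1ccccc1)c1ccccc1
Why: Silylation of the primary alcohol gives an ether (the future C12 oxygen) that should survive the organolithium, Grignard, hydride and Lewis-acid steps ahead.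

Step 2
Reactants: 2 tert-butyl(but-3-yn-1-yloxy)diphenylsilane
Product: 4 5-[(tert-butyldiphenylsilyl)oxy]pent-2-yn-1-ol, via lithium acetylide 3 (not isolated)
Conditions: n-BuLi, THF, −78 °C; (CH2O)n, −78 °C to rt
Reagents that add atoms: formaldehyde (from paraformaldehyde), C=O
Why: Addition of the lithium acetylide to formaldehyde (alkynylation of an aldehyde) installs C7 as a propargylic carbinol that will direct the next step.

Step 3
Reactants: 4 5-[(tert-butyldiphenylsilyl)oxy]pent-2-yn-1-ol; 5 (trimethylsilyl)methylmagnesium chloride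
Product: 6 (Z)-5-[(tert-butyldiphenylsilyl)oxy]-2-[(trimethylsilyl)methyl]pent-2-en-1-ol (CH2SiMe3 cis to the CH2CH2O chain)
Conditions: 5 (3.5 equiv), CuI (10 mol %), Et2O–THF, reflux
Reagents that add atoms: none
Why: Copper-catalysed anti-carbomagnesiation of a propargylic alcohol puts the carbon group on the alkyne carbon next to the carbinol and magnesium on the far carbon in a five-membered alkenylmagnesium alkoxide, so protonation should leave CH2SiMe3 cis to the C11–C12 chain, the allylsilane geometry the cascade needs.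

Step 4
Reactants: 6 (Z)-5-[(tert-butyldiphenylsilyl)oxy]-2-[(trimethylsilyl)methyl]pent-2-en-1-ol
Product: 8 tert-butyl{[(3E)-5-bromo-4-[(trimethylsilyl)methyl]pent-3-en-1-yl]oxy}diphenylsilane, via mesylate 7 (not isolated)
Conditions: MsCl, Et3N, THF, −40 °C; LiBr, 0 °C
Reagents that add atoms: lithium bromide, [Li+].[Br-]
Why: Mesylation followed by SN2 displacement with bromide makes the C7 electrophile under non-acidic conditions that should not protodesilylate the allylsilane.

Step 5
Reactants: 9 geranyl bromide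
Product: 10 geranyl phenyl sulfone
Conditions: PhSO2Na, DMF, rt
Reagents that add atoms: sodium benzenesulfinate, [Na+].[O-]S(=O)c1ccccc1
Why: S-alkylation of the sulfinate by the allylic bromide (SN2) gives an allylic sulfone that deactivates the C5=C10 alkene toward the next oxidation and later serves as the C6 carbanion.

Step 6
Reactants: 10 geranyl phenyl sulfone
Product: 11 6,7-epoxygeranyl phenyl sulfone (racemic)
Conditions: mCPBA, NaHCO3, CH2Cl2, 0 °C
Reagents that add atoms: 3-chloroperoxybenzoic acid, OOC(=O)c1cccc(Cl)c1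
Why: Prilezhaev epoxidation should select the electron-rich terminal alkene because the other one is deactivated by the allylic sulfonyl group; the new stereocentre is destroyed in the next step.

Step 7
Reactants: 11 6,7-epoxygeranyl phenyl sulfone (racemic)
Product: 13 (4E)-4-methyl-6-(phenylsulfonyl)hex-4-enal, via diol 12 (not isolated)
Conditions: H5IO6, THF–H2O, 0 °C to rt
Reagents that add atoms: none
Why: Periodic acid hydrolyses the epoxide to the vicinal diol and cleaves it (glycol cleavage) to the C3 aldehyde and acetone.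

Step 8
Reactants: 13 (4E)-4-methyl-6-(phenylsulfonyl)hex-4-enal; 14 methyl 2-[bis(2,2,2-trifluoroethoxy)phosphoryl]propanoate
Product: 16 methyl (2Z,6E)-2,6-dimethyl-8-(phenylsulfonyl)octa-2,6-dienoate, via potassium phosphonate carbanion 15 (not isolated)
Conditions: KN(SiMe3)2, 18-crown-6, THF, −78 °C; then 13, −78 °C
Reagents that add atoms: none
Why: The Still–Gennari variant of the Horner–Wadsworth–Emmons olefination, run with preformed phosphonate anion so that no free amide base meets the sulfone, should give the Z enoate in which the ester carbon (C19) is cis to the chain.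

Step 9
Reactants: 16 methyl (2Z,6E)-2,6-dimethyl-8-(phenylsulfonyl)octa-2,6-dienoate
Product: 17 (2Z,6E)-2,6-dimethyl-8-(phenylsulfonyl)octa-2,6-dien-1-ol
Conditions: i-Bu2AlH (2.5 equiv), CH2Cl2, −78 °C
Reagents that add atoms: none
Why: 1,2-Reduction of the enoate by the aluminium hydride gives the Z allylic alcohol without affecting the sulfone or either alkene geometry.

Step 10
Reactants: 17 (2Z,6E)-2,6-dimethyl-8-(phenylsulfonyl)octa-2,6-dien-1-ol; 8 tert-butyl{[(3E)-5-bromo-4-[(trimethylsilyl)methyl]pent-3-en-1-yl]oxy}diphenylsilane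
Product: 19 (2Z,6E,10Z)-13-[(tert-butyldiphenylsilyl)oxy]-2,6-dimethyl-8-(phenylsulfonyl)-10-[(trimethylsilyl)methyl]trideca-2,6,10-trien-1-ol (racemic at the sulfonyl carbon), via dilithio derivative 18 (not isolated)
Conditions: n-BuLi (2.1 equiv), THF–DMPU, −78 °C; then 8, −78 to −20 °C
Reagents that add atoms: none
Why: Double deprotonation gives the alkoxide and the allylic α-sulfonyl carbanion, and the much more nucleophilic carbanion should be alkylated by the allylic bromide (sulfone alkylation) to form C6–C7; the new stereocentre is removed in the next step.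

Step 11
Reactants: 19 (2Z,6E,10Z)-13-[(tert-butyldiphenylsilyl)oxy]-2,6-dimethyl-8-(phenylsulfonyl)-10-[(trimethylsilyl)methyl]trideca-2,6,10-trien-1-ol
Product: 20 (2Z,6E,10Z)-13-[(tert-butyldiphenylsilyl)oxy]-2,6-dimethyl-10-[(trimethylsilyl)methyl]trideca-2,6,10-trien-1-ol
Conditions: PdCl2(dppp) (5 mol %; dppp = Ph2P(CH2)3PPh2), LiEt3BH (3.5 equiv), THF, 0 °C
Reagents that add atoms: none
Why: Palladium-catalysed hydride desulfonylation of the allylic sulfone goes through a π-allylpalladium complex that is reduced at its less substituted end (C6), so the E C5=C10 alkene should stay in place.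

Step 12
Reactants: 20 (2Z,6E,10Z)-13-[(tert-butyldiphenylsilyl)oxy]-2,6-dimethyl-10-[(trimethylsilyl)methyl]trideca-2,6,10-trien-1-ol
Product: 21 [(2S,3R)-3-{(3E,7Z)-10-[(tert-butyldiphenylsilyl)oxy]-3-methyl-7-[(trimethylsilyl)methyl]deca-3,7-dien-1-yl}-2-methyloxiran-2-yl]methanol
Conditions: Ti(OiPr)4 (15 mol %), L-(+)-diethyl tartrate (18 mol %), t-BuOOH, 4 Å molecular sieves, CH2Cl2, −20 °C
Reagents that add atoms: tert-butyl hydroperoxide, CC(C)(C)OO
Why: Sharpless asymmetric epoxidation is directed by the allylic hydroxyl, so only C3=C4 should react, and the L-(+)-tartrate delivers oxygen to the face that gives the (2S,3R) epoxide, which fixes C3 and puts the CH2O group cis to the chain on C4.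

Step 13
Reactants: 21 [(2S,3R)-3-{(3E,7Z)-10-[(tert-butyldiphenylsilyl)oxy]-3-methyl-7-[(trimethylsilyl)methyl]deca-3,7-dien-1-yl}-2-methyloxiran-2-yl]methanol
Product: 22 tert-butyl{[(2S,3R)-3-{(3E,7Z)-10-[(tert-butyldiphenylsilyl)oxy]-3-methyl-7-[(trimethylsilyl)methyl]deca-3,7-dien-1-yl}-2-methyloxiran-2-yl]methoxy}diphenylsilane
Conditions: TBDPSCl, imidazole, DMAP (cat.), CH2Cl2, 0 °C to rt
Reagents that add atoms: tert-butyl(chloro)diphenylsilane, CC(C)(C)[Si](Cl)(c1ccccc1)c1ccccc1
Why: Silylation of the primary alcohol gives a bulky, non-chelating ether, so that the Lewis acid of the next step is not steered by a free C19 hydroxyl.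

Step 14
Reactants: 22 tert-butyl{[(2S,3R)-3-{(3E,7Z)-10-[(tert-butyldiphenylsilyl)oxy]-3-methyl-7-[(trimethylsilyl)methyl]deca-3,7-dien-1-yl}-2-methyloxiran-2-yl]methoxy}diphenylsilane
Product: 23 (1R,2R,4aS,5R,8aS)-5-{2-[(tert-butyldiphenylsilyl)oxy]ethyl}-1-{[(tert-butyldiphenylsilyl)oxy]methyl}-1,4a-dimethyl-6-methylidenedecahydronaphthalen-2-ol (free C3 hydroxyl, C12 and C19 silyl ethers, C8=C17)
Conditions: MeAlCl2 (2.5 equiv), CH2Cl2, −78 °C; Et3N, then aq NaHCO3
Reagents that add atoms: none
Why: MeAlCl2 binds the epoxide oxygen, the C5=C10 alkene opens the C4–O bond from the rear to close ring A, the developing C10 cation is taken by C9 of the allylsilane to close ring B, and the β-silyl cation at C8 then loses Me3Si so that only the exocyclic C8=C17 alkene can form. The closest known reaction type is the Lewis-acid-promoted, epoxide-initiated cation–olefin polycyclisation terminated by an allylsilane. Ring A closes 6-endo at the epoxide carbon C4 through a chair, and ring B closes 6-endo-trig at the allylsilane through a second chair. C3 keeps the epoxide configuration and ends with its oxygen equatorial; C4 is set by inversion, which turns the CH2OSi group that was cis to the chain into the axial C19; C5 and C10 follow from anti addition across the E C5=C10 alkene (trans fusion); C9 follows from the allylsilane geometry (C7 trans to C11), which puts the side chain equatorial. The step needs opening at C4 and not C3, a chair–chair fold and a single alkene position: the tertiary C4 in a six-membered transition state should secure the first, the two stereodefined alkenes the second and silicon the third. Because the β-oxygen on C19 slows ionisation, a strong aprotic Lewis acid at low temperature is chosen to keep the opening concerted with alkene participation.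

Step 15
Reactants: 23 (1R,2R,4aS,5R,8aS)-5-{2-[(tert-butyldiphenylsilyl)oxy]ethyl}-1-{[(tert-butyldiphenylsilyl)oxy]methyl}-1,4a-dimethyl-6-methylidenedecahydronaphthalen-2-ol
Product: 24 2-[(1R,4aS,5R,6R,8aS)-6-hydroxy-5-(hydroxymethyl)-5,8a-dimethyl-2-methylidenedecahydronaphthalen-1-yl]ethanol (3,12,19-triol)
Conditions: Bu4NF (3 equiv), THF, rt to 40 °C
Reagents that add atoms: none
Why: Fluoride-mediated desilylation should remove both silyl ethers and leave the alkene and all stereocentres unchanged.

Step 16
Reactants: 24 2-[(1R,4aS,5R,6R,8aS)-6-hydroxy-5-(hydroxymethyl)-5,8a-dimethyl-2-methylidenedecahydronaphthalen-1-yl]ethanol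
Product: 25 3,19-O-isopropylidene acetal of triol 24 (free C12 hydroxyl)
Conditions: Me2C(OMe)2, PPTS (cat.), acetone, rt; aq NaHCO3
Reagents that add atoms: 2,2-dimethoxypropane, COC(C)(C)OC
Why: Acid-catalysed transketalisation closes the six-membered isopropylidene acetal on the 1,3-diol (O3 and O19), while a mixed ketal on the lone primary C12 hydroxyl should hydrolyse on work-up.

Step 17
Reactants: 25 3,19-O-isopropylidene acetal of triol 24
Product: 26 C12 aldehyde of the 3,19-O-isopropylidene decalin
Conditions: Dess–Martin periodinane, NaHCO3, CH2Cl2, 0 °C to rt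
Reagents that add atoms: none
Why: Dess–Martin oxidation gives the aldehyde under buffered conditions that should spare the acetonide and avoid an acid-promoted carbonyl–ene reaction with C8=C17.

Step 18
Reactants: 27 (S)-3-hydroxy-γ-butyrolactone
Product: 28 (4S)-4-[(tert-butyldimethylsilyl)oxy]oxolan-2-one
Conditions: TBSCl, imidazole, DMF, rt
Reagents that add atoms: tert-butyl(chloro)dimethylsilane, CC(C)(C)[Si](C)(C)Cl
Why: Silylation turns the hydroxyl into a poor leaving group for the enolate chemistry that follows and carries the C14 stereocentre over unchanged from the chiral pool.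

Step 19
Reactants: 28 (4S)-4-[(tert-butyldimethylsilyl)oxy]oxolan-2-one; 26 C12 aldehyde of the 3,19-O-isopropylidene decalin
Product: 30 aldol adduct (C12 carbinol; lactone joined at C13; 14-O-TBS; 3,19-O-isopropylidene; mixture of C12 and C13 epimers), via lithium enolate 29 (not isolated)
Conditions: LiN(iPr)2, THF, −78 °C; then 26, −78 °C; AcOH, −78 °C
Reagents that add atoms: none
Why: Aldol addition of the lactone lithium enolate at −78 °C should form C12–C13 faster than the enolate expels its β-silyloxy group; C12 and C13 need no control because both lose their configuration in the next step.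

Step 20
Reactants: 30 aldol adduct
Product: 32 14-O-(tert-butyldimethylsilyl)-3,19-O-isopropylideneandrographolide, via mesylate 31 (not isolated)
Conditions: MsCl, Et3N, CH2Cl2, 0 °C; then DBU, 0 °C to rt
Reagents that add atoms: none
Why: Mesylation and E1cB elimination through the lactone enolate should expel the better leaving group (mesylate on C12, not silyloxide on C14) and give the thermodynamically preferred E alkylidene lactone with C11 trans to the carbonyl.

Step 21
Reactants: 32 14-O-(tert-butyldimethylsilyl)-3,19-O-isopropylideneandrographolide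
Product: 33 3,19-O-isopropylideneandrographolide
Conditions: HF·pyridine, pyridine, THF, 0 °C to rt
Reagents that add atoms: none
Why: Buffered hydrogen fluoride cleaves the allylic silyl ether without a strong base, which should avoid vinylogous loss of the C14 oxygen and leave the acetonide in place.

Step 22
Reactants: 33 3,19-O-isopropylideneandrographolide
Product: 34 14-O-acetyl-3,19-O-isopropylideneandrographolide
Conditions: Ac2O, pyridine, DMAP (cat.), CH2Cl2, 0 °C
Reagents that add atoms: acetic anhydride, CC(=O)OC(C)=O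
Why: Acylation of the only free hydroxyl (C14) under mild, weakly basic conditions should give the acetate with retention at C14.

Step 23
Reactants: 34 14-O-acetyl-3,19-O-isopropylideneandrographolide
Product: 35 14-O-acetylandrographolide (CNP0077248.1)
Conditions: AcOH–H2O (7:3), rt
Reagents that add atoms: none
Why: Mild aqueous acid hydrolyses the isopropylidene acetal to the C3 and C19 hydroxyls and should neither cleave nor eliminate the allylic C14 acetate.

**Compound list**

1 | 3-butyn-1-ol | C#CCCO | starting material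
2 | tert-butyl(but-3-yn-1-yloxy)diphenylsilane | C#CCCO[Si](c1ccccc1)(c1ccccc1)C(C)(C)C | intermediate
3 | lithium acetylide of 2 | [Li]C#CCCO[Si](c1ccccc1)(c1ccccc1)C(C)(C)C | intermediate
4 | 5-[(tert-butyldiphenylsilyl)oxy]pent-2-yn-1-ol | OCC#CCCO[Si](c1ccccc1)(c1ccccc1)C(C)(C)C | intermediate
5 | (trimethylsilyl)methylmagnesium chloride | C[Si](C)(C)C[Mg]Cl | starting material
6 | (Z)-5-[(tert-butyldiphenylsilyl)oxy]-2-[(trimethylsilyl)methyl]pent-2-en-1-ol | OC/C(C[Si](C)(C)C)=C/CCO[Si](c1ccccc1)(c1ccccc1)C(C)(C)C | intermediate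
7 | methanesulfonate of 6 | CS(=O)(=O)OC/C(C[Si](C)(C)C)=C/CCO[Si](c1ccccc1)(c1ccccc1)C(C)(C)C | intermediate
8 | tert-butyl{[(3E)-5-bromo-4-[(trimethylsilyl)methyl]pent-3-en-1-yl]oxy}diphenylsilane | BrC/C(C[Si](C)(C)C)=C/CCO[Si](c1ccccc1)(c1ccccc1)C(C)(C)C | intermediate
9 | geranyl bromide, (2E)-1-bromo-3,7-dimethylocta-2,6-diene | CC(C)=CCC/C(C)=C/CBr | starting material
10 | geranyl phenyl sulfone, {[(2E)-3,7-dimethylocta-2,6-dien-1-yl]sulfonyl}benzene | CC(C)=CCC/C(C)=C/CS(=O)(=O)c1ccccc1 | intermediate
11 | 6,7-epoxygeranyl phenyl sulfone (racemic) | CC1(C)OC1CC/C(C)=C/CS(=O)(=O)c2ccccc2 | intermediate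
12 | (6E)-2,6-dimethyl-8-(phenylsulfonyl)oct-6-ene-2,3-diol (racemic) | CC(C)(O)C(O)CC/C(C)=C/CS(=O)(=O)c1ccccc1 | intermediate
13 | (4E)-4-methyl-6-(phenylsulfonyl)hex-4-enal | O=CCC/C(C)=C/CS(=O)(=O)c1ccccc1 | intermediate
14 | methyl 2-[bis(2,2,2-trifluoroethoxy)phosphoryl]propanoate | COC(=O)C(C)P(=O)(OCC(F)(F)F)OCC(F)(F)F | starting material
15 | potassium salt of the carbanion of 14 | [K+].COC(=O)[C-](C)P(=O)(OCC(F)(F)F)OCC(F)(F)F | intermediate
16 | methyl (2Z,6E)-2,6-dimethyl-8-(phenylsulfonyl)octa-2,6-dienoate | COC(=O)/C(C)=C\CC/C(C)=C/CS(=O)(=O)c1ccccc1 | intermediate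
17 | (2Z,6E)-2,6-dimethyl-8-(phenylsulfonyl)octa-2,6-dien-1-ol | OC/C(C)=C\CC/C(C)=C/CS(=O)(=O)c1ccccc1 | intermediate
18 | dilithio derivative of 17 (lithium alkoxide, α-sulfonyl carbanion) | [Li]OC/C(C)=C\CC/C(C)=C/C([Li])S(=O)(=O)c1ccccc1 | intermediate
19 | (2Z,6E,10Z)-13-[(tert-butyldiphenylsilyl)oxy]-2,6-dimethyl-8-(phenylsulfonyl)-10-[(trimethylsilyl)methyl]trideca-2,6,10-trien-1-ol (racemic at C8) | OC/C(C)=C\CC/C(C)=C/C(C/C(C[Si](C)(C)C)=C/CCO[Si](c1ccccc1)(c1ccccc1)C(C)(C)C)S(=O)(=O)c1ccccc1 | intermediate
20 | (2Z,6E,10Z)-13-[(tert-butyldiphenylsilyl)oxy]-2,6-dimethyl-10-[(trimethylsilyl)methyl]trideca-2,6,10-trien-1-ol | OC/C(C)=C\CC/C(C)=C/CC/C(C[Si](C)(C)C)=C/CCO[Si](c1ccccc1)(c1ccccc1)C(C)(C)C | intermediate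
21 | [(2S,3R)-3-{(3E,7Z)-10-[(tert-butyldiphenylsilyl)oxy]-3-methyl-7-[(trimethylsilyl)methyl]deca-3,7-dien-1-yl}-2-methyloxiran-2-yl]methanol | C[C@@]1(CO)O[C@@H]1CC/C(C)=C/CC/C(C[Si](C)(C)C)=C/CCO[Si](c2ccccc2)(c2ccccc2)C(C)(C)C | intermediate
22 | tert-butyl{[(2S,3R)-3-{(3E,7Z)-10-[(tert-butyldiphenylsilyl)oxy]-3-methyl-7-[(trimethylsilyl)methyl]deca-3,7-dien-1-yl}-2-methyloxiran-2-yl]methoxy}diphenylsilane | C[C@@]1(CO[Si](c2ccccc2)(c2ccccc2)C(C)(C)C)O[C@@H]1CC/C(C)=C/CC/C(C[Si](C)(C)C)=C/CCO[Si](c3ccccc3)(c3ccccc3)C(C)(C)C | intermediate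
23 | (1R,2R,4aS,5R,8aS)-5-{2-[(tert-butyldiphenylsilyl)oxy]ethyl}-1-{[(tert-butyldiphenylsilyl)oxy]methyl}-1,4a-dimethyl-6-methylidenedecahydronaphthalen-2-ol | C=C1CC[C@@H]2[C@](C)(CO[Si](c3ccccc3)(c3ccccc3)C(C)(C)C)[C@H](O)CC[C@@]2(C)[C@@H]1CCO[Si](c4ccccc4)(c4ccccc4)C(C)(C)C | intermediate
24 | 2-[(1R,4aS,5R,6R,8aS)-6-hydroxy-5-(hydroxymethyl)-5,8a-dimethyl-2-methylidenedecahydronaphthalen-1-yl]ethanol | C=C1CC[C@@H]2[C@](C)(CO)[C@H](O)CC[C@@]2(C)[C@@H]1CCO | intermediate
25 | 3,19-O-isopropylidene acetal of triol 24 (free C12 hydroxyl) | C=C1CC[C@@H]2[C@](C)(COC(C)(C)O3)[C@H]3CC[C@@]2(C)[C@@H]1CCO | intermediate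
26 | C12 aldehyde of the 3,19-O-isopropylidene decalin | C=C1CC[C@@H]2[C@](C)(COC(C)(C)O3)[C@H]3CC[C@@]2(C)[C@@H]1CC=O | intermediate
27 | (S)-3-hydroxy-γ-butyrolactone, (4S)-4-hydroxyoxolan-2-one | O=C1C[C@H](O)CO1 | starting material
28 | (4S)-4-[(tert-butyldimethylsilyl)oxy]oxolan-2-one | O=C1C[C@H](O[Si](C)(C)C(C)(C)C)CO1 | intermediate
29 | lithium enolate of 28 | [Li]OC1=C[C@H](O[Si](C)(C)C(C)(C)C)CO1 | intermediate
30 | aldol adduct of 26 and 28 (C12 carbinol, 14-O-TBS, 3,19-O-isopropylidene; C12 and C13 epimers) | C=C1CC[C@@H]2[C@](C)(COC(C)(C)O3)[C@H]3CC[C@@]2(C)[C@@H]1CC(O)C1C(=O)OC[C@H]1O[Si](C)(C)C(C)(C)C | intermediate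
31 | C12 methanesulfonate of 30 | C=C1CC[C@@H]2[C@](C)(COC(C)(C)O3)[C@H]3CC[C@@]2(C)[C@@H]1CC(OS(C)(=O)=O)C1C(=O)OC[C@H]1O[Si](C)(C)C(C)(C)C | intermediate
32 | 14-O-(tert-butyldimethylsilyl)-3,19-O-isopropylideneandrographolide | C=C1CC[C@@H]2[C@](C)(COC(C)(C)O3)[C@H]3CC[C@@]2(C)[C@@H]1C/C=C1/C(=O)OC[C@H]1O[Si](C)(C)C(C)(C)C | intermediate
33 | 3,19-O-isopropylideneandrographolide | C=C1CC[C@@H]2[C@](C)(COC(C)(C)O3)[C@H]3CC[C@@]2(C)[C@@H]1C/C=C1/C(=O)OC[C@H]1O | intermediate
34 | 14-O-acetyl-3,19-O-isopropylideneandrographolide | C=C1CC[C@@H]2[C@](C)(COC(C)(C)O3)[C@H]3CC[C@@]2(C)[C@@H]1C/C=C1/C(=O)OC[C@H]1OC(C)=O | intermediate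
35 | 14-O-acetylandrographolide (CNP0077248.1) | C=C1CC[C@@H]2[C@](C)(CO)[C@H](O)CC[C@@]2(C)[C@@H]1C/C=C1/C(=O)OC[C@H]1OC(C)=O | target

**Step count and risks**

Total step count: 23. Longest linear sequence: 18 steps (steps 5–17 and 19–23, from geranyl bromide 9).

The three steps most likely to fail:

Step 14 (cascade bicyclisation). Heterolysis of the C4–O bond is slowed by the electron-withdrawing C19 oxygen and by the bulk of the silyloxymethyl group that must become axial. A 1,2-hydride shift from C3 (ketone formation) or proton loss from the C10 cation after ring A could then outrun the second ring closure. The fallback sets out from epoxy alcohol 21 and comes back at triol 24. It cyclises 21 one stage earlier, with the Lewis acid tethered to the substrate: MeAlCl2 (2.2 equiv, CH2Cl2, −78 °C) first converts the free C19 hydroxyl into its chloroaluminium alkoxide. That removes the bulky silyl group, makes the β-oxygen less electron-withdrawing and holds the aluminium next to the epoxide oxygen. Closure at the tertiary C4 through the six-membered chair should still be preferred over five-membered closure at C3. The expected product is the 12-O-silyl diol (1R,2R,4aS,5R,8aS)-5-{2-[(tert-butyldiphenylsilyl)oxy]ethyl}-1-(hydroxymethyl)-1,4a-dimethyl-6-methylidenedecahydronaphthalen-2-ol F1, which Bu4NF in THF would convert into 24; step 13 is skipped.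

Step 19 (aldol addition). The lithium enolate could expel its β-silyloxy group (E1cB) before it adds, and the basic enolate could enolise aldehyde 26 in place of adding to it. The fallback sets out from lactone 28 and aldehyde 26 and comes back at aldol adduct 30. The enolate is trapped as it forms (LiN(iPr)2 with Me3SiCl present, THF, −78 °C) as the silyl ketene acetal (4S)-4-[(tert-butyldimethylsilyl)oxy]-2-[(trimethylsilyl)oxy]-4,5-dihydrofuran F2. This neutral nucleophile is then added to 26 in a Mukaiyama aldol reaction (BF3·OEt2, CH2Cl2, −78 °C), which avoids a free basic enolate; aqueous work-up would give 30.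

Step 3 (anti-carbomagnesiation). The weakly nucleophilic silylmethyl Grignard reagent may add sluggishly to the internal alkyne, leaving conversion incomplete or eroding the regio- and stereocontrol that the magnesium chelate provides. The fallback sets out from propargylic alcohol 4 and comes back at allylsilane alcohol 6. Ruthenium-catalysed trans-hydrostannation (Bu3SnH, [Cp*RuCl]4, CH2Cl2, rt), in which the hydroxyl steers tin to the neighbouring alkyne carbon, should give (Z)-5-[(tert-butyldiphenylsilyl)oxy]-2-(tributylstannyl)pent-2-en-1-ol F3. Iododestannylation with retention (I2, CH2Cl2, 0 °C) should give (Z)-5-[(tert-butyldiphenylsilyl)oxy]-2-iodopent-2-en-1-ol F4. Kumada coupling of F4 with 5 (excess, Pd(PPh3)4 as zerovalent palladium catalyst, THF, rt to 50 °C) would then deliver 6 with the same alkene geometry.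

Further compounds
F1 | step 14 | (1R,2R,4aS,5R,8aS)-5-{2-[(tert-butyldiphenylsilyl)oxy]ethyl}-1-(hydroxymethyl)-1,4a-dimethyl-6-methylidenedecahydronaphthalen-2-ol | C=C1CC[C@@H]2[C@](C)(CO)[C@H](O)CC[C@@]2(C)[C@@H]1CCO[Si](c3ccccc3)(c3ccccc3)C(C)(C)C
F2 | step 19 | (4S)-4-[(tert-butyldimethylsilyl)oxy]-2-[(trimethylsilyl)oxy]-4,5-dihydrofuran | C[Si](C)(C)OC1=C[C@H](O[Si](C)(C)C(C)(C)C)CO1
F3 | step 3 | (Z)-5-[(tert-butyldiphenylsilyl)oxy]-2-(tributylstannyl)pent-2-en-1-ol | OC/C([Sn](CCCC)(CCCC)CCCC)=C/CCO[Si](c1ccccc1)(c1ccccc1)C(C)(C)C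
F4 | step 3 | (Z)-5-[(tert-butyldiphenylsilyl)oxy]-2-iodopent-2-en-1-ol | OC/C(I)=C/CCO[Si](c1ccccc1)(c1ccccc1)C(C)(C)C
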